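**Plan**
- Cuts: the six O–benzyl bonds go last; C2 is traced back to its epimer and C3–H to C3–OH; the core is then cut at O1–C7a and C3a–C3 into a ring C/D aryne and a ring A/B alpha-oxy ketone. The remaining cuts are the aryl–CH2 bond of the C6 ethyl chain and the CH–aryl bond of the ketone.
- Enabling feature: O1 (on C7a) and C3 (on C3a) sit on neighbouring carbons of ring C and the C4 oxygen flanks C3a. A C3a,C7a-aryne polarised by that oxygen therefore takes an alkoxide at C7a and leaves the carbanion at C3a, next to the ketone.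
- Forward order: ring C/D silyl triflate (chain by B-alkyl Suzuki coupling, silicon by directed metalation between the two oxygens); ring A/B silyloxy ketone (ketone alpha-arylation, enolate hydroxylation); the annulation then closes the dihydrofuran ring, the only ring formed; deoxygenation, C2 epimerisation and debenzylation finish.
- Stereochemistry: the (S)-carbinol centre comes from reagent-controlled enolate hydroxylation. It steers hydride to C3 anti to ring A (fixing C3 as S), and acid equilibration then inverts C2 to give the trans (2S,3S) compound.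

Key step: step 12

Conventions: benzofuran numbering (O1, C2, C3, C3a, C4 to C7, C7a) is used for the core; ring A is the aryl group on C2, ring B the aryl group on C3, ring C the fused benzene ring, ring D the oxyphenyl end of the C6 ethyl chain; Bn = benzyl.

Remark: the sense of induction in step 10 is carried over from the hydroxylation of 1,2-diphenylethanone with the same oxaziridine; the configuration of 22 would be confirmed before the fragments are joined, and the antipodal oxaziridine would be used if the opposite sense were found.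

**Route**

Step 1
Reactants: 1 3,5-dibromophenol
Product: 2 1-(benzyloxy)-3,5-dibromobenzene
Conditions: BnBr, K2CO3, DMF, rt
Reagents that add atoms: benzyl bromide, BrCc1ccccc1
Why: Williamson ether synthesis on an acidic phenol; benzyl is chosen because all six phenol ethers can be removed at the end by neutral hydrogenolysis.

Step 2
Reactants: 2 1-(benzyloxy)-3,5-dibromobenzene
Product: 5 3-(benzyloxy)-5-bromophenol, via aryllithium 3 (not isolated), via dimethyl arylboronate 4 (not isolated)
Conditions: n-BuLi (1.05 equiv), Et2O, −78 °C; B(OMe)3, −78 °C to rt; H2O2 (30% aq), 0 °C to rt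
Reagents that add atoms: hydrogen peroxide, OO
Why: Bromine–lithium exchange on the symmetrical dibromide should stop after one exchange because the aryllithium resists a second one, and borylation followed by boronate oxidation (aryl migration from boron to oxygen) turns that carbon into the phenol, so the two ring C oxygens are told apart without a statistical step.

Step 3
Reactants: 6 4-(benzyloxy)benzaldehyde
Product: 7 1-(benzyloxy)-4-ethenylbenzene
Conditions: CH3PPh3Br, KOtBu, THF, 0 °C to rt
Reagents that add atoms: methyltriphenylphosphonium bromide, C[P+](c1ccccc1)(c1ccccc1)c1ccccc1.[Br-]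
Why: Wittig methylenation of an aromatic aldehyde with the non-stabilised ylide is routine and supplies the styrene that donates the two chain carbons.

Step 4
Reactants: 5 3-(benzyloxy)-5-bromophenol; 7 1-(benzyloxy)-4-ethenylbenzene
Product: 9 3-(benzyloxy)-5-{2-[4-(benzyloxy)phenyl]ethyl}phenol, via alkylborane 8 (not isolated)
Conditions: 7, 9-BBN dimer, THF, 0 °C to rt; then 5, PdCl2(dppf) (5 mol%), K3PO4 (3 M aq), DMF, 60 °C
Reagents that add atoms: none
Why: Anti-Markovnikov hydroboration of the styrene followed by B-alkyl Suzuki–Miyaura coupling with the aryl bromide forms the saturated ArCH2CH2Ar link directly, so no alkene has to be hydrogenated beside benzyl ethers, and the free phenol is tolerated as its phenoxide.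

Step 5
Reactants: 9 3-(benzyloxy)-5-{2-[4-(benzyloxy)phenyl]ethyl}phenol
Product: 10 3-(benzyloxy)-5-{2-[4-(benzyloxy)phenyl]ethyl}phenyl N-(propan-2-yl)carbamate
Conditions: i-PrNCO, Et3N (0.2 equiv), CH2Cl2, rt
Reagents that add atoms: isopropyl isocyanate, CC(C)N=C=O
Why: Base-catalysed addition of the phenol to the isocyanate gives an N-monoalkyl carbamate, a strong ortho-directing group that can later be removed under mild, non-reducing conditions.

Step 6
Reactants: 10 3-(benzyloxy)-5-{2-[4-(benzyloxy)phenyl]ethyl}phenyl N-(propan-2-yl)carbamate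
Product: 14 3-(benzyloxy)-5-{2-[4-(benzyloxy)phenyl]ethyl}-2-(trimethylsilyl)phenyl N-(propan-2-yl)carbamate, via N-silyl carbamate 11 (not isolated), via aryllithium 12 (not isolated), via N-silyl C-silyl carbamate 13 (not isolated)
Conditions: TBSOTf, TMEDA, Et2O, 0 °C to rt; n-BuLi, TMEDA, −78 °C; TMSCl, −78 °C to rt; aq NaHSO4 work-up
Reagents that add atoms: chlorotrimethylsilane, C[Si](C)(C)Cl
Why: Directed ortho-metalation: after temporary N-silylation the carbamate and the benzyloxy group jointly direct lithiation to the carbon between them, which at −78 °C should be kinetically far more acidic than the benzylic ether positions, and silylation followed by acidic loss of the N-silyl group places the trimethylsilyl group on the future C3a.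

Step 7
Reactants: 14 3-(benzyloxy)-5-{2-[4-(benzyloxy)phenyl]ethyl}-2-(trimethylsilyl)phenyl N-(propan-2-yl)carbamate
Product: 16 3-(benzyloxy)-5-{2-[4-(benzyloxy)phenyl]ethyl}-2-(trimethylsilyl)phenyl trifluoromethanesulfonate, via silylphenol 15 (not isolated)
Conditions: DBU, Et2NH, MeCN, 40 °C; then PhNTf2, rt
Reagents that add atoms: N-phenylbis(trifluoromethanesulfonimide), O=S(=O)(N(c1ccccc1)S(=O)(=O)C(F)(F)F)C(F)(F)F
Why: E1cB cleavage of the N–H carbamate (the isocyanate is scavenged by Et2NH) frees the phenoxide, which is triflated in the same flask, so the ortho-silylaryl triflate is obtained without exposing the protodesilylation-prone silylphenol to acid.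

Step 8
Reactants: 17 4-bromobenzene-1,3-diol
Product: 18 2,4-bis(benzyloxy)-1-bromobenzene
Conditions: BnBr (2.2 equiv), K2CO3, DMF, 50 °C
Reagents that add atoms: benzyl bromide, BrCc1ccccc1
Why: Twofold Williamson ether synthesis gives the ring A bromide with the same hydrogenolysable protection.

Step 9
Reactants: 18 2,4-bis(benzyloxy)-1-bromobenzene; 19 1-[3,5-bis(benzyloxy)phenyl]ethan-1-one
Product: 20 1-[3,5-bis(benzyloxy)phenyl]-2-[2,4-bis(benzyloxy)phenyl]ethan-1-one
Conditions: Pd(OAc)2 (2 mol%), XPhos (4 mol%), NaOtBu (2.2 equiv), toluene, 80 °C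
Reagents that add atoms: none
Why: Pd-catalysed alpha-arylation of the methyl ketone enolate with the aryl bromide; the more acidic product is held as its enolate by the second equivalent of base, which should suppress diarylation, and the bulky biarylphosphine copes with the ortho-alkoxy bromide.

Step 10
Reactants: 20 1-[3,5-bis(benzyloxy)phenyl]-2-[2,4-bis(benzyloxy)phenyl]ethan-1-one
Product: 22 (2S)-1-[3,5-bis(benzyloxy)phenyl]-2-[2,4-bis(benzyloxy)phenyl]-2-hydroxyethan-1-one, via sodium enolate 21 (not isolated)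
Conditions: NaN(SiMe3)2 (1.1 equiv), THF, −78 °C; (+)-(camphorylsulfonyl)oxaziridine (1.3 equiv), −78 °C; aq NH4Cl at −78 °C
Reagents that add atoms: (+)-(2R,8aS)-(camphorylsulfonyl)oxaziridine, O=S3(=O)C[C@@]12CC[C@@H](C1(C)C)C[C@]24ON34
Why: Asymmetric hydroxylation of the (Z)-sodium enolate by oxygen transfer from the enantiopure N-sulfonyloxaziridine (Davis oxidation) sets the carbinol centre under reagent control, with the (S) sense assigned by analogy with 1,2-diphenylethanone, while the cold neutral quench avoids enediolate racemisation and crystallisation should raise the enantiomeric purity if needed.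

Step 11
Reactants: 22 (2S)-1-[3,5-bis(benzyloxy)phenyl]-2-[2,4-bis(benzyloxy)phenyl]-2-hydroxyethan-1-one
Product: 23 (2S)-1-[3,5-bis(benzyloxy)phenyl]-2-[2,4-bis(benzyloxy)phenyl]-2-[(trimethylsilyl)oxy]ethan-1-one
Conditions: TMSCl, imidazole, CH2Cl2, 0 °C
Reagents that add atoms: chlorotrimethylsilane, C[Si](C)(C)Cl
Why: Silylation of the secondary alcohol with a weak base that should not enolise the ketol masks the hydroxyl as a group that fluoride removes, so that step 12 can run without any proton source.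

Step 12
Reactants: 16 3-(benzyloxy)-5-{2-[4-(benzyloxy)phenyl]ethyl}-2-(trimethylsilyl)phenyl trifluoromethanesulfonate; 23 (2S)-1-[3,5-bis(benzyloxy)phenyl]-2-[2,4-bis(benzyloxy)phenyl]-2-[(trimethylsilyl)oxy]ethan-1-one
Product: 27 (2S,3S)-4-(benzyloxy)-2-[2,4-bis(benzyloxy)phenyl]-3-[3,5-bis(benzyloxy)phenyl]-6-{2-[4-(benzyloxy)phenyl]ethyl}-2,3-dihydro-1-benzofuran-3-ol, via cesium alkoxide 24 (not isolated), via aryne 25 (not isolated), via aryl anion 26 (not isolated)
Conditions: CsF (3 equiv), MeCN, 0 °C to rt, 16 added slowly to 23 and CsF; aq NH4Cl work-up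
Reagents that add atoms: none
Why: Proposed new method: fluoride first strips the O-silyl group of 23 to give the aprotic cesium alkoxide 24 and, more slowly, triggers 1,2-elimination of 16 to aryne 25; the alkoxide oxygen adds to the aryne carbon remote from the benzyloxy group (the future C7a), which leaves the carbanion at C3a (26) where the inductive pull of the C4 oxygen stabilises it, and this anion adds to the neighbouring ketone to give the C3 alkoxide. The closest known reaction type is the aryne annulation in which a heteroatom nucleophile adds and the resulting aryl anion is trapped within the same molecule by a carbonyl group, as in xanthone formation from salicylates and 3-hydroxyindoline formation from alpha-amino ketones; an alpha-silyloxy ketone has not been shown in this role. The dihydrofuran ring closes by 5-exo-trig attack of the C3a anion on the C3 carbonyl carbon. The new C3 centre is controlled by the C2 centre, the bulky ring B being expected to turn away from ring A so that the hydroxyl ends up cis to ring A, although either C3 epimer would serve because step 13 removes this oxygen through a planar cation. The step needs attack at C7a only, which the 3-alkoxy substituent of the aryne secures, and retention of the C2 configuration, which the absence of any proton source and of free base is meant to secure, since the alkoxide is released only from the silyl ether and cannot enolise without becoming a dianion.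

Step 13
Reactants: 27 (2S,3S)-4-(benzyloxy)-2-[2,4-bis(benzyloxy)phenyl]-3-[3,5-bis(benzyloxy)phenyl]-6-{2-[4-(benzyloxy)phenyl]ethyl}-2,3-dihydro-1-benzofuran-3-ol
Product: 29 (2R,3S)-4-(benzyloxy)-2-[2,4-bis(benzyloxy)phenyl]-3-[3,5-bis(benzyloxy)phenyl]-6-{2-[4-(benzyloxy)phenyl]ethyl}-2,3-dihydro-1-benzofuran (rings A and B cis), via C3 cation 28 (not isolated)
Conditions: Et3SiH (10 equiv), TFA (5 equiv), CH2Cl2, −40 to −20 °C; Et3N quench at −20 °C
Reagents that add atoms: none
Why: Ionic hydrogenation of a tertiary diaryl carbinol: acid ionises the C3–OH bond to a cation stabilised by ring B and by the two ortho oxygens of ring C, and the silane should deliver hydride to the face opposite ring A, which creates the C3 stereocentre with H3 trans to ring A (rings A and B cis) whichever C3 epimer of 27 enters, while silane present before the acid and the low temperature are meant to outrun loss of H2 to the benzofuran.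

Step 14
Reactants: 29 (2R,3S)-4-(benzyloxy)-2-[2,4-bis(benzyloxy)phenyl]-3-[3,5-bis(benzyloxy)phenyl]-6-{2-[4-(benzyloxy)phenyl]ethyl}-2,3-dihydro-1-benzofuran
Product: 31 (2S,3S)-4-(benzyloxy)-2-[2,4-bis(benzyloxy)phenyl]-3-[3,5-bis(benzyloxy)phenyl]-6-{2-[4-(benzyloxy)phenyl]ethyl}-2,3-dihydro-1-benzofuran (rings A and B trans), via ring-opened cation 30 (not isolated)
Conditions: TFA (5 vol%), CH2Cl2, 0 °C to rt
Reagents that add atoms: none
Why: Acid-mediated epimerisation of a 2-aryl-2,3-dihydrobenzofuran: the O1–C2 bond ionises reversibly because ring A carries alkoxy groups ortho and para to C2, and 5-exo reclosure of the phenol onto the benzylic cation should funnel the material to the thermodynamically preferred trans arrangement, inverting C2 while C3 is untouched.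

Step 15
Reactants: 31 (2S,3S)-4-(benzyloxy)-2-[2,4-bis(benzyloxy)phenyl]-3-[3,5-bis(benzyloxy)phenyl]-6-{2-[4-(benzyloxy)phenyl]ethyl}-2,3-dihydro-1-benzofuran
Product: 32 (2S,3S)-2-(2,4-dihydroxyphenyl)-3-(3,5-dihydroxyphenyl)-6-[2-(4-hydroxyphenyl)ethyl]-2,3-dihydro-1-benzofuran-4-ol
Conditions: H2 (1 atm), 10% Pd/C, EtOAc/MeOH, rt
Reagents that add atoms: none
Why: Hydrogenolysis of the six aryl benzyl ethers over palladium should be much faster than cleavage of the cyclic O1–C2 benzylic ether (as in polyphenolic flavan chemistry), there is no alkene to reduce, and no stereocentre is touched.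

**Compound list**

1 | 3,5-dibromophenol | Oc1cc(Br)cc(Br)c1 | starting material
2 | 1-(benzyloxy)-3,5-dibromobenzene | Brc1cc(Br)cc(OCc2ccccc2)c1 | intermediate
3 | [3-(benzyloxy)-5-bromophenyl]lithium (not isolated) | [Li]c1cc(Br)cc(OCc2ccccc2)c1 | intermediate
4 | dimethyl [3-(benzyloxy)-5-bromophenyl]boronate (not isolated) | COB(OC)c1cc(Br)cc(OCc2ccccc2)c1 | intermediate
5 | 3-(benzyloxy)-5-bromophenol | Oc1cc(Br)cc(OCc2ccccc2)c1 | intermediate
6 | 4-(benzyloxy)benzaldehyde | O=Cc1ccc(OCc2ccccc2)cc1 | starting material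
7 | 1-(benzyloxy)-4-ethenylbenzene | C=Cc1ccc(OCc2ccccc2)cc1 | intermediate
8 | 9-{2-[4-(benzyloxy)phenyl]ethyl}-9-borabicyclo[3.3.1]nonane (not isolated) | C(Cc1ccc(OCc2ccccc2)cc1)B1C2CCCC1CCC2 | intermediate
9 | 3-(benzyloxy)-5-{2-[4-(benzyloxy)phenyl]ethyl}phenol | Oc1cc(CCc2ccc(OCc3ccccc3)cc2)cc(OCc2ccccc2)c1 | intermediate
10 | 3-(benzyloxy)-5-{2-[4-(benzyloxy)phenyl]ethyl}phenyl N-(propan-2-yl)carbamate | CC(C)NC(=O)Oc1cc(CCc2ccc(OCc3ccccc3)cc2)cc(OCc2ccccc2)c1 | intermediate
11 | N-[tert-butyl(dimethyl)silyl] derivative of 10 (not isolated) | CC(C)N([Si](C)(C)C(C)(C)C)C(=O)Oc1cc(CCc2ccc(OCc3ccccc3)cc2)cc(OCc2ccccc2)c1 | intermediate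
12 | 2-lithio derivative of 11, lithium between the carbamate and benzyloxy carbons (not isolated) | CC(C)N([Si](C)(C)C(C)(C)C)C(=O)Oc1cc(CCc2ccc(OCc3ccccc3)cc2)cc(OCc2ccccc2)c1[Li] | intermediate
13 | 2-(trimethylsilyl) derivative of 11 (not isolated) | CC(C)N([Si](C)(C)C(C)(C)C)C(=O)Oc1cc(CCc2ccc(OCc3ccccc3)cc2)cc(OCc2ccccc2)c1[Si](C)(C)C | intermediate
14 | 3-(benzyloxy)-5-{2-[4-(benzyloxy)phenyl]ethyl}-2-(trimethylsilyl)phenyl N-(propan-2-yl)carbamate | CC(C)NC(=O)Oc1cc(CCc2ccc(OCc3ccccc3)cc2)cc(OCc2ccccc2)c1[Si](C)(C)C | intermediate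
15 | 3-(benzyloxy)-5-{2-[4-(benzyloxy)phenyl]ethyl}-2-(trimethylsilyl)phenol (not isolated) | Oc1cc(CCc2ccc(OCc3ccccc3)cc2)cc(OCc2ccccc2)c1[Si](C)(C)C | intermediate
16 | 3-(benzyloxy)-5-{2-[4-(benzyloxy)phenyl]ethyl}-2-(trimethylsilyl)phenyl trifluoromethanesulfonate | FC(F)(F)S(=O)(=O)Oc1cc(CCc2ccc(OCc3ccccc3)cc2)cc(OCc2ccccc2)c1[Si](C)(C)C | intermediate
17 | 4-bromobenzene-1,3-diol | Oc1ccc(Br)c(O)c1 | starting material
18 | 2,4-bis(benzyloxy)-1-bromobenzene | Brc1ccc(OCc2ccccc2)cc1OCc1ccccc1 | intermediate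
19 | 1-[3,5-bis(benzyloxy)phenyl]ethan-1-one | CC(=O)c1cc(OCc2ccccc2)cc(OCc2ccccc2)c1 | starting material
20 | 1-[3,5-bis(benzyloxy)phenyl]-2-[2,4-bis(benzyloxy)phenyl]ethan-1-one | O=C(Cc1ccc(OCc2ccccc2)cc1OCc1ccccc1)c1cc(OCc2ccccc2)cc(OCc2ccccc2)c1 | intermediate
21 | sodium (Z)-enolate of 20 (not isolated) | [Na+].[O-]/C(=C\c1ccc(OCc2ccccc2)cc1OCc1ccccc1)c1cc(OCc2ccccc2)cc(OCc2ccccc2)c1 | intermediate
22 | (2S)-1-[3,5-bis(benzyloxy)phenyl]-2-[2,4-bis(benzyloxy)phenyl]-2-hydroxyethan-1-one | O[C@@H](c1ccc(OCc2ccccc2)cc1OCc1ccccc1)C(=O)c1cc(OCc2ccccc2)cc(OCc2ccccc2)c1 | intermediate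
23 | (2S)-1-[3,5-bis(benzyloxy)phenyl]-2-[2,4-bis(benzyloxy)phenyl]-2-[(trimethylsilyl)oxy]ethan-1-one | C[Si](C)(C)O[C@@H](c1ccc(OCc2ccccc2)cc1OCc1ccccc1)C(=O)c1cc(OCc2ccccc2)cc(OCc2ccccc2)c1 | intermediate
24 | cesium (S)-alkoxide of 22 (not isolated) | [Cs+].[O-][C@@H](c1ccc(OCc2ccccc2)cc1OCc1ccccc1)C(=O)c1cc(OCc2ccccc2)cc(OCc2ccccc2)c1 | intermediate
25 | 3-(benzyloxy)-5-{2-[4-(benzyloxy)phenyl]ethyl}benzyne, triple bond between the former C–Si and C–OTf carbons (not isolated) | C1(OCc2ccccc2)=CC(CCc3ccc(OCc4ccccc4)cc3)=CC#C1 | intermediate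
26 | cesium aryl anion: (S)-aryl ether of 22 with the carbanion at C3a (not isolated) | [Cs+].[c-]1c(OCc2ccccc2)cc(CCc2ccc(OCc3ccccc3)cc2)cc1O[C@@H](c1ccc(OCc2ccccc2)cc1OCc1ccccc1)C(=O)c1cc(OCc2ccccc2)cc(OCc2ccccc2)c1 | intermediate
27 | (2S,3S)-4-(benzyloxy)-2-[2,4-bis(benzyloxy)phenyl]-3-[3,5-bis(benzyloxy)phenyl]-6-{2-[4-(benzyloxy)phenyl]ethyl}-2,3-dihydro-1-benzofuran-3-ol (OH cis to ring A) | c1ccccc1COc1ccc(CCc2cc(OCc4ccccc4)c3c(c2)O[C@@H](c2ccc(OCc4ccccc4)cc2OCc2ccccc2)[C@]3(O)c2cc(OCc4ccccc4)cc(OCc4ccccc4)c2)cc1 | intermediate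
28 | C3 benzylic cation from 27, C2 unchanged (not isolated) | c1ccccc1COc1ccc(CCc2cc(OCc4ccccc4)c3c(c2)O[C@@H](c2ccc(OCc4ccccc4)cc2OCc2ccccc2)[C+]3c2cc(OCc4ccccc4)cc(OCc4ccccc4)c2)cc1 | intermediate
29 | (2R,3S)-4-(benzyloxy)-2-[2,4-bis(benzyloxy)phenyl]-3-[3,5-bis(benzyloxy)phenyl]-6-{2-[4-(benzyloxy)phenyl]ethyl}-2,3-dihydro-1-benzofuran (cis) | c1ccccc1COc1ccc(CCc2cc(OCc4ccccc4)c3c(c2)O[C@@H](c2ccc(OCc4ccccc4)cc2OCc2ccccc2)[C@H]3c2cc(OCc4ccccc4)cc(OCc4ccccc4)c2)cc1 | intermediate
30 | ring-opened benzylic cation from 29: free C7a phenol, cation at C2, C3 unchanged (not isolated) | c1ccccc1COc1ccc(CCc2cc(OCc4ccccc4)c(c(O)c2)[C@@H]([CH+]c2ccc(OCc4ccccc4)cc2OCc2ccccc2)c2cc(OCc4ccccc4)cc(OCc4ccccc4)c2)cc1 | intermediate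
31 | (2S,3S)-4-(benzyloxy)-2-[2,4-bis(benzyloxy)phenyl]-3-[3,5-bis(benzyloxy)phenyl]-6-{2-[4-(benzyloxy)phenyl]ethyl}-2,3-dihydro-1-benzofuran (trans) | c1ccccc1COc1ccc(CCc2cc(OCc4ccccc4)c3c(c2)O[C@H](c2ccc(OCc4ccccc4)cc2OCc2ccccc2)[C@H]3c2cc(OCc4ccccc4)cc(OCc4ccccc4)c2)cc1 | intermediate
32 | (2S,3S)-2-(2,4-dihydroxyphenyl)-3-(3,5-dihydroxyphenyl)-6-[2-(4-hydroxyphenyl)ethyl]-2,3-dihydro-1-benzofuran-4-ol (trans) | Oc1ccc(CCc2cc(O)c3c(c2)O[C@H](c2ccc(O)cc2O)[C@H]3c2cc(O)cc(O)c2)cc1 | target

**Step count and risks**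

Total step count: 15 (seven to silyl triflate 16, four to silyloxy ketone 23, four from the annulation onward).
Longest linear sequence: 10 steps (steps 1, 2, 4, 5, 6, 7, 12, 13, 14, 15) from 3,5-dibromophenol.

Steps most likely to fail:

Step 12 (proposed new method). What may go wrong: the cesium alkoxide may lose its configuration or be consumed at the triflate sulfur before the aryne is trapped; the aryl anion may be quenched before ring closure; the product alkoxide may be arylated a second time. The fallback uses known chemistry and no aryne; it sets out from carbamate 10 and ketone 20 and comes back at 27. Aryllithium 12, generated from 10 as in step 6, is quenched with I2 instead of TMSCl to give the N-silyl iodo carbamate F1, which the acidic work-up converts into iodo carbamate F2. DBU and Et2NH then remove the carbamate to give 2-iodophenol F3. Ketone 20 is hydroxylated as in step 10 but with the (−)-oxaziridine to give (R)-ketol F4. Mitsunobu etherification of F3 with F4 (PPh3, DIAD, THF, 0 °C) inverts the carbinol centre and should give (S)-aryl ether F5. Iodine–lithium exchange with t-BuLi at −100 °C gives aryllithium F6, which closes onto the ketone (Parham cyclisation) to return 27.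

Step 13. What may go wrong: loss of H2 from the C3 cation to give the achiral 2,3-diarylbenzofuran, reductive opening of the acid-labile O1–C2 bond by the silane, or hydride delivery to both faces. The fallback replaces the cation by a radical; it sets out from 27 and comes back at 29. NaH, CS2 and MeI convert 27 into S-methyl xanthate F7, which cannot undergo thermal syn-elimination because H2 is trans to the C3 oxygen. Bu3SnH with AIBN in toluene at 80 °C (Barton–McCombie deoxygenation) generates benzylic radical F8, which should take hydrogen from the stannane on the face opposite ring A and so return the cis ether 29 without any acid.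

Step 14. What may go wrong: the ring-opened cation may lose H3 (scrambling C3 through a triarylethene), alkylate another electron-rich ring, or the benzyl ethers may suffer under acid. The fallback reverses the order of the last two operations; it sets out from 29 and comes back at 32. Hydrogenolysis of 29 (H2, Pd/C, EtOAc/MeOH) gives the cis hexaphenol F9. With the para-hydroxyl of ring A free, very dilute acid (HCl, MeOH, rt) should open O1–C2 to the para-quinone methide F10 under far milder conditions than the benzyl-protected series needs. Either of the two equivalent ring C hydroxyls of F10 can close onto it to give the trans compound 32.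

**Further compounds**

F1 | step 12 | 3-(benzyloxy)-5-{2-[4-(benzyloxy)phenyl]ethyl}-2-iodophenyl N-[tert-butyl(dimethyl)silyl]-N-(propan-2-yl)carbamate | CC(C)N([Si](C)(C)C(C)(C)C)C(=O)Oc1cc(CCc2ccc(OCc3ccccc3)cc2)cc(OCc2ccccc2)c1I
F2 | step 12 | 3-(benzyloxy)-5-{2-[4-(benzyloxy)phenyl]ethyl}-2-iodophenyl N-(propan-2-yl)carbamate | CC(C)NC(=O)Oc1cc(CCc2ccc(OCc3ccccc3)cc2)cc(OCc2ccccc2)c1I
F3 | step 12 | 3-(benzyloxy)-5-{2-[4-(benzyloxy)phenyl]ethyl}-2-iodophenol | Oc1cc(CCc2ccc(OCc3ccccc3)cc2)cc(OCc2ccccc2)c1I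
F4 | step 12 | (2R)-1-[3,5-bis(benzyloxy)phenyl]-2-[2,4-bis(benzyloxy)phenyl]-2-hydroxyethan-1-one | O[C@H](c1ccc(OCc2ccccc2)cc1OCc1ccccc1)C(=O)c1cc(OCc2ccccc2)cc(OCc2ccccc2)c1
F5 | step 12 | (2S)-2-(3-(benzyloxy)-5-{2-[4-(benzyloxy)phenyl]ethyl}-2-iodophenoxy)-1-[3,5-bis(benzyloxy)phenyl]-2-[2,4-bis(benzyloxy)phenyl]ethan-1-one | Ic1c(OCc2ccccc2)cc(CCc2ccc(OCc3ccccc3)cc2)cc1O[C@@H](c1ccc(OCc2ccccc2)cc1OCc1ccccc1)C(=O)c1cc(OCc2ccccc2)cc(OCc2ccccc2)c1
F6 | step 12 | aryllithium from F5 (lithium in place of iodine) | [Li]c1c(OCc2ccccc2)cc(CCc2ccc(OCc3ccccc3)cc2)cc1O[C@@H](c1ccc(OCc2ccccc2)cc1OCc1ccccc1)C(=O)c1cc(OCc2ccccc2)cc(OCc2ccccc2)c1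
F7 | step 13 | O-[(2S,3S)-4-(benzyloxy)-2-[2,4-bis(benzyloxy)phenyl]-3-[3,5-bis(benzyloxy)phenyl]-6-{2-[4-(benzyloxy)phenyl]ethyl}-2,3-dihydro-1-benzofuran-3-yl] S-methyl carbonodithioate | c1ccccc1COc1ccc(CCc2cc(OCc4ccccc4)c3c(c2)O[C@@H](c2ccc(OCc4ccccc4)cc2OCc2ccccc2)[C@]3(OC(=S)SC)c2cc(OCc4ccccc4)cc(OCc4ccccc4)c2)cc1
F8 | step 13 | C3 benzylic radical from F7, C2 unchanged | c1ccccc1COc1ccc(CCc2cc(OCc4ccccc4)c3c(c2)O[C@@H](c2ccc(OCc4ccccc4)cc2OCc2ccccc2)[C]3c2cc(OCc4ccccc4)cc(OCc4ccccc4)c2)cc1
F9 | step 14 | (2R,3S)-2-(2,4-dihydroxyphenyl)-3-(3,5-dihydroxyphenyl)-6-[2-(4-hydroxyphenyl)ethyl]-2,3-dihydro-1-benzofuran-4-ol (cis) | Oc1ccc(CCc2cc(O)c3c(c2)O[C@@H](c2ccc(O)cc2O)[C@H]3c2cc(O)cc(O)c2)cc1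
F10 | step 14 | para-quinone methide from F9: O1–C2 opened, ring A as 3-hydroxy-4-methylidenecyclohexa-2,5-dien-1-one, C3 unchanged | Oc1ccc(CCc2cc(O)c(c(O)c2)[C@@H](C=C2C=CC(=O)C=C2O)c2cc(O)cc(O)c2)cc1
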